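**Retrosynthetic overview**

- The target comes from a protected ten-membered cis-lactone by one acid unmasking. That lactone comes from an open-chain bromo-enal by a CrCl2-catalysed ring-closing 2-(methoxycarbonyl)allylation at C6–C7: the ten-membered carbocycle closes first, and the γ-lactone forms directly afterwards by lactonisation of the syn hydroxy ester.
- The bromo-enal comes from a C8–C9 allylboration between an α-chiral 2-substituted allyl pinacol boronate (C1–C6, C9, C10, C14, C15) and a small bromo-enal (C7, C8, C11–C13), followed by isovalerylation at C8.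
- The allylboronate comes from lithiation–borylation of a primary carbamate with an acetal-bearing alkenyl boronate (from 2-vinyl-1,3-dioxolane). The carbamate comes from a Negishi coupling (C3–C4) of a (Z)-iodoalkene (from but-2-yne-1,4-diol) with a 3-(carbamoyloxy)propylzinc reagent.
- The small bromo-enal comes from the Morita–Baylis–Hillman adduct of 2,2-dimethoxyacetaldehyde and methyl acrylate.

Assumption: the SMILES is read as drawn, i.e. 6R,7S,8R with H6 and H7 cis (cis-fused lactone) and both ring alkenes with the ring carbons cis (each E by CIP); C1–C15 are germacrane locants (C6 bears the lactone oxygen, C7 the acrylate carbon C11, C8 the ester, C10 the formyl carbon C14, C4 the hydroxymethyl carbon C15, C12 is the lactone carbonyl, C13 the exocyclic methylene).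

Abbreviations: TBS = tert-butyldimethylsilyl; TES = triethylsilyl; TMS = trimethylsilyl; pin = pinacolato; SPhos = 2-dicyclohexylphosphino-2′,6′-dimethoxybiphenyl; PPTS = pyridinium p-toluenesulfonate; L = 3,6-di-tert-butyl-1,8-bis[(4S)-4-isopropyl-4,5-dihydro-1,3-oxazol-2-yl]-9H-carbazole.

**Route**

Step 1
Reactants: 1 but-2-yne-1,4-diol
Product: 2 4-[(tert-butyldimethylsilyl)oxy]but-2-yn-1-ol
Conditions: TBSCl (1 equiv), 1 (3 equiv), imidazole, THF, 0 °C
Reagents that add atoms: tert-butyldimethylsilyl chloride, CC(C)(C)[Si](C)(C)Cl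
Why: Statistical mono-silylation (silyl ether formation) of the symmetrical diol used in excess, so that only one hydroxyl is capped; no stereocentre is involved.

Step 2
Reactants: 2 4-[(tert-butyldimethylsilyl)oxy]but-2-yn-1-ol
Product: 4 (2Z)-4-[(tert-butyldimethylsilyl)oxy]-3-iodobut-2-en-1-ol, via alkenylalanate 3 (not isolated)
Conditions: NaAlH2(OCH2CH2OCH3)2, THF, 0 °C; then I2, THF, −78 → 0 °C
Reagents that add atoms: iodine, II
Why: Hydroxyl-directed trans-hydroalumination of the propargylic alcohol puts aluminium on the distal alkyne carbon inside a five-membered alkoxy-alanate, and iodinolysis with retention gives the iodoalkene with iodine cis to the CH2OH group, which fixes the later C4=C5 geometry.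

Step 3
Reactants: 4 (2Z)-4-[(tert-butyldimethylsilyl)oxy]-3-iodobut-2-en-1-ol
Product: 5 (2Z)-4-[(tert-butyldimethylsilyl)oxy]-3-iodo-1-[(triethylsilyl)oxy]but-2-ene
Conditions: TESCl, imidazole, CH2Cl2, 0 °C
Reagents that add atoms: triethylsilyl chloride, CC[Si](Cl)(CC)CC
Why: Routine silyl ether formation on the primary allylic alcohol, chosen because a triethylsilyl ether is cleaved far faster than the tert-butyldimethylsilyl ether later on.

Step 4
Reactants: 6 3-bromopropan-1-ol
Product: 7 3-bromopropyl N,N-diisopropylcarbamate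
Conditions: i-Pr2NCOCl, Et3N, CH2Cl2, reflux
Reagents that add atoms: N,N-diisopropylcarbamoyl chloride, CC(C)N(C(C)C)C(Cl)=O
Why: O-Carbamoylation gives the Hoppe-type N,N-diisopropylcarbamate that later directs the enantioselective lithiation.

Step 5
Reactants: 7 3-bromopropyl N,N-diisopropylcarbamate; 5 (2Z)-4-[(tert-butyldimethylsilyl)oxy]-3-iodo-1-[(triethylsilyl)oxy]but-2-ene
Product: 9 (4E)-4-{[(tert-butyldimethylsilyl)oxy]methyl}-6-[(triethylsilyl)oxy]hex-4-en-1-yl N,N-diisopropylcarbamate, via alkylzinc bromide 8 (not isolated)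
Conditions: 7, Zn dust, LiCl, THF, 50 °C; then 5, Pd(OAc)2 (2 mol %), SPhos (4 mol %), THF, 25 °C
Reagents that add atoms: none
Why: Negishi sp3–sp2 cross-coupling: LiCl-assisted zinc insertion into the primary bromide, oxidative addition of zerovalent palladium to the alkenyl iodide and reductive elimination with retention of alkene geometry, so C3 ends cis to C6.

Step 6
Reactants: 10 2-ethenyl-1,3-dioxolane
Product: 11 2-(1,2-dibromoethyl)-1,3-dioxolane (racemic)
Conditions: Br2, CH2Cl2, −20 °C
Reagents that add atoms: bromine, BrBr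
Why: Electrophilic anti-addition of bromine to the vinyl group; the new stereocentre is racemic and is destroyed in the next step.

Step 7
Reactants: 11 2-(1,2-dibromoethyl)-1,3-dioxolane
Product: 12 2-(1-bromoethenyl)-1,3-dioxolane
Conditions: KOtBu, THF, 0 °C
Reagents that add atoms: none
Why: E2 dehydrobromination removes the more acidic proton on the carbon flanked by bromine and the acetal, giving the 2-bromoacrolein acetal.

Step 8
Reactants: 12 2-(1-bromoethenyl)-1,3-dioxolane
Product: 13 2-[1-(1,3-dioxolan-2-yl)ethenyl]-4,4,5,5-tetramethyl-1,3,2-dioxaborolane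
Conditions: B2pin2, PdCl2(PPh3)2 (3 mol %), PPh3 (6 mol %), KOPh, toluene, 50 °C
Reagents that add atoms: bis(pinacolato)diboron, CC1(C)OB(OC1(C)C)B2OC(C)(C)C(C)(C)O2
Why: Miyaura borylation (oxidative addition of zerovalent palladium to the alkenyl bromide, transmetallation with the phenoxide-activated diboron reagent, reductive elimination) gives the 1,1-disubstituted alkenylboronate.

Step 9
Reactants: 9 (4E)-4-{[(tert-butyldimethylsilyl)oxy]methyl}-6-[(triethylsilyl)oxy]hex-4-en-1-yl N,N-diisopropylcarbamate; 13 2-[1-(1,3-dioxolan-2-yl)ethenyl]-4,4,5,5-tetramethyl-1,3,2-dioxaborolane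
Product: 16 2-[(3R,6E)-6-{[(tert-butyldimethylsilyl)oxy]methyl}-2-(1,3-dioxolan-2-yl)-8-[(triethylsilyl)oxy]octa-1,6-dien-3-yl]-4,4,5,5-tetramethyl-1,3,2-dioxaborolane, via lithio carbamate 14 (not isolated), via lithium boronate complex 15 (not isolated)
Conditions: s-BuLi, (−)-sparteine, Et2O, −78 °C, 5 h; 13, −78 °C, 1 h; MgBr2·OEt2, then 35 °C, 12 h
Reagents that add atoms: none
Why: Hoppe–Aggarwal lithiation–borylation: (−)-sparteine-mediated removal of the pro-S proton gives a configurationally stable lithio carbamate, the boronate adds with retention and the alkenyl group undergoes a stereospecific 1,2-metallate shift with inversion as the carbamate leaves, which sets C1 as R.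

Step 10
Reactants: 17 2,2-dimethoxyacetaldehyde; 18 methyl prop-2-enoate
Product: 19 methyl 3-hydroxy-4,4-dimethoxy-2-methylidenebutanoate (racemic)
Conditions: 1,4-diazabicyclo[2.2.2]octane (0.5 equiv), 1,4-dioxane/H2O, 25 °C
Reagents that add atoms: none
Why: Morita–Baylis–Hillman reaction of the activated α-alkoxy aldehyde with the acrylate; the carbinol stereocentre is racemic and is removed in the next step.

Step 11
Reactants: 19 methyl 3-hydroxy-4,4-dimethoxy-2-methylidenebutanoate
Product: 20 methyl (2Z)-2-(bromomethyl)-4,4-dimethoxybut-2-enoate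
Conditions: N-bromosuccinimide, Me2S, CH2Cl2, 0 → 25 °C
Reagents that add atoms: N-bromosuccinimide, O=C1CCC(=O)N1Br
Why: Corey–Kim-type activation of the allylic alcohol followed by SN2′ delivery of bromide gives the thermodynamically favoured (Z)-2-(bromomethyl)enoate with the acetal carbon trans to the ester.

Step 12
Reactants: 20 methyl (2Z)-2-(bromomethyl)-4,4-dimethoxybut-2-enoate
Product: 21 methyl (2Z)-2-(bromomethyl)-4-oxobut-2-enoate
Conditions: CF3CO2H, H2O, CH2Cl2, 0 °C; used at once
Reagents that add atoms: water, O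
Why: Acid-catalysed acetal hydrolysis; the formyl group stays trans to the ester, the arrangement that cannot close to a hydroxybutenolide.

Step 13
Reactants: 16 the (3R,6E)-allylboronate; 21 methyl (2Z)-2-(bromomethyl)-4-oxobut-2-enoate
Product: 23 methyl (2Z,4R,6E,10E)-2-(bromomethyl)-10-{[(tert-butyldimethylsilyl)oxy]methyl}-6-(1,3-dioxolan-2-yl)-4-hydroxy-12-[(triethylsilyl)oxy]dodeca-2,6,10-trienoate, via O-boryl adduct 22 (not isolated)
Conditions: toluene, 4 Å molecular sieves, 25 °C, 36 h; then pH 7 phosphate buffer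
Reagents that add atoms: none
Why: Closed chair (Zimmerman–Traxler) allylboration: A1,2 strain with the dioxolanyl group on C10 and the pinacol ring put the C2 chain axial, so the C1=C10 alkene forms with C2 cis to C9 and the C1 configuration is transferred to C8 (R) with the enal substituent equatorial.

Step 14
Reactants: 23 the C8 alcohol; 24 3-methylbutanoyl chloride
Product: 25 methyl (2Z,4R,6E,10E)-2-(bromomethyl)-10-{[(tert-butyldimethylsilyl)oxy]methyl}-6-(1,3-dioxolan-2-yl)-4-[(3-methylbutanoyl)oxy]-12-[(triethylsilyl)oxy]dodeca-2,6,10-trienoate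
Conditions: 2,6-lutidine, CH2Cl2, 0 → 25 °C
Reagents that add atoms: none
Why: O-Acylation of the secondary allylic alcohol with the acid chloride, using a hindered pyridine base that does not attack the allylic bromide.

Step 15
Reactants: 25 the C8 isovalerate
Product: 26 methyl (2Z,4R,6E,10E)-2-(bromomethyl)-10-{[(tert-butyldimethylsilyl)oxy]methyl}-6-(1,3-dioxolan-2-yl)-12-hydroxy-4-[(3-methylbutanoyl)oxy]dodeca-2,6,10-trienoate
Conditions: PPTS (0.2 equiv), MeOH/CH2Cl2 (1:1), 0 °C
Reagents that add atoms: none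
Why: Acid-catalysed methanolysis of the primary triethylsilyl ether, which is about two orders of magnitude faster than loss of the tert-butyldimethylsilyl ether.

Step 16
Reactants: 26 the C6 allylic alcohol
Product: 27 methyl (2Z,4R,6E,10E)-2-(bromomethyl)-10-{[(tert-butyldimethylsilyl)oxy]methyl}-6-(1,3-dioxolan-2-yl)-4-[(3-methylbutanoyl)oxy]-12-oxododeca-2,6,10-trienoate
Conditions: MnO2 (20 equiv), CH2Cl2, 25 °C
Reagents that add atoms: none
Why: MnO2 oxidation of the primary allylic alcohol under neutral conditions keeps the enal geometry (C6 cis to C3) and leaves every other group untouched.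

Step 17
Reactants: 27 the open-chain bromo-enal
Product: 30 (3aS,4R,6E,10E,11aR)-10-{[(tert-butyldimethylsilyl)oxy]methyl}-6-(1,3-dioxolan-2-yl)-3-methylidene-2-oxo-2,3,3a,4,5,8,9,11a-octahydrocyclodeca[b]furan-4-yl 3-methylbutanoate, via trimethylsilyl ether 28 (not isolated), via hydroxy ester 29 (not isolated)
Conditions: CrCl2 (10 mol %), L (12 mol %), i-Pr2NEt (30 mol %), Mn powder (3 equiv), TMSCl (2 equiv), THF, 27 added over 12 h (final 2 mM), 25 °C; then 10 % aq. citric acid, THF, 25 °C
Reagents that add atoms: none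
Why: Proposed new method: a CrCl2-catalysed, ligand-controlled ring-closing 2-(alkoxycarbonyl)allylation in which divalent chromium (regenerated by Mn from the trivalent state) inserts into the allylic C–Br bond, the (Z)-γ-substituted allylchromium carrying the tridentate ligand adds through a closed six-membered chair transition state to the Si face of the tethered C6 aldehyde to give the syn adduct (C6 R, hence the cis lactone after loss of methanol), C7 (S) is fixed because the tether can reach C7 only on the face anti to the C8 acyloxy group in the A1,3-strain-minimised rotamer, and TMSCl turns the chromium alkoxide over; the closest known reactions are the stoichiometric CrCl2 (Nozaki–Hiyama) ring closure of ω-formyl allylic bromides to ten-membered germacranolides and the intermolecular chromium-catalysed asymmetric 2-(alkoxycarbonyl)allylation of aldehydes.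

Step 18
Reactants: 30 the protected ten-membered lactone
Product: 31 (3aS,4R,6E,10E,11aR)-6-formyl-10-(hydroxymethyl)-3-methylidene-2-oxo-2,3,3a,4,5,8,9,11a-octahydrocyclodeca[b]furan-4-yl 3-methylbutanoate
Conditions: 1 M aq. HCl/THF (1:3), 0 → 25 °C
Reagents that add atoms: water, O
Why: Aqueous acid removes the primary silyl ether and hydrolyses the conjugated dioxolane in one operation while the lactone, the ester and the stereocentres are unaffected.

**Compound list**

1 | but-2-yne-1,4-diol | OCC#CCO | starting material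
2 | 4-[(tert-butyldimethylsilyl)oxy]but-2-yn-1-ol | OCC#CCO[Si](C)(C)C(C)(C)C | intermediate
3 | sodium alkenylalanate: five-membered ring Al–O–C6–C5=C4, Al on C4, two 2-methoxyethoxy groups on Al | [Na+].COCCO[Al-]1(OCCOC)OCC=C1CO[Si](C)(C)C(C)(C)C | intermediate
4 | (2Z)-4-[(tert-butyldimethylsilyl)oxy]-3-iodobut-2-en-1-ol | OC/C=C(\I)CO[Si](C)(C)C(C)(C)C | intermediate
5 | (2Z)-4-[(tert-butyldimethylsilyl)oxy]-3-iodo-1-[(triethylsilyl)oxy]but-2-ene | CC[Si](CC)(CC)OC/C=C(\I)CO[Si](C)(C)C(C)(C)C | intermediate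
6 | 3-bromopropan-1-ol | OCCCBr | starting material
7 | 3-bromopropyl N,N-diisopropylcarbamate | BrCCCOC(=O)N(C(C)C)C(C)C | intermediate
8 | {3-[(diisopropylcarbamoyl)oxy]propyl}zinc bromide | Br[Zn]CCCOC(=O)N(C(C)C)C(C)C | intermediate
9 | (4E)-4-{[(tert-butyldimethylsilyl)oxy]methyl}-6-[(triethylsilyl)oxy]hex-4-en-1-yl N,N-diisopropylcarbamate | CC[Si](CC)(CC)OC/C=C(/CO[Si](C)(C)C(C)(C)C)CCCOC(=O)N(C(C)C)C(C)C | intermediate
10 | 2-ethenyl-1,3-dioxolane | C=CC1OCCO1 | starting material
11 | 2-(1,2-dibromoethyl)-1,3-dioxolane (racemic) | BrCC(Br)C1OCCO1 | intermediate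
12 | 2-(1-bromoethenyl)-1,3-dioxolane | C=C(Br)C1OCCO1 | intermediate
13 | 2-[1-(1,3-dioxolan-2-yl)ethenyl]-4,4,5,5-tetramethyl-1,3,2-dioxaborolane | C=C(B1OC(C)(C)C(C)(C)O1)C2OCCO2 | intermediate
14 | (1S)-1-lithio derivative of 9, as its (−)-sparteine complex | CC[Si](CC)(CC)OC/C=C(/CO[Si](C)(C)C(C)(C)C)CC[C@H]([Li])OC(=O)N(C(C)C)C(C)C | intermediate
15 | lithium boronate complex: boron carries pinacol, the alkenyl group of 13 and C1 of 14 (retention at C1) | CC[Si](CC)(CC)OC/C=C(/CO[Si](C)(C)C(C)(C)C)CC[C@H]([B-]1(OC(C)(C)C(C)(C)O1)C(=C)C2OCCO2)OC(=O)N(C(C)C)C(C)C.[Li+] | intermediate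
16 | 2-[(3R,6E)-6-{[(tert-butyldimethylsilyl)oxy]methyl}-2-(1,3-dioxolan-2-yl)-8-[(triethylsilyl)oxy]octa-1,6-dien-3-yl]-4,4,5,5-tetramethyl-1,3,2-dioxaborolane | CC[Si](CC)(CC)OC/C=C(/CO[Si](C)(C)C(C)(C)C)CC[C@@H](B1OC(C)(C)C(C)(C)O1)C(=C)C2OCCO2 | intermediate
17 | 2,2-dimethoxyacetaldehyde | COC(OC)C=O | starting material
18 | methyl prop-2-enoate | C=CC(=O)OC | starting material
19 | methyl 3-hydroxy-4,4-dimethoxy-2-methylidenebutanoate (racemic) | COC(OC)C(O)C(=C)C(=O)OC | intermediate
20 | methyl (2Z)-2-(bromomethyl)-4,4-dimethoxybut-2-enoate | COC(OC)/C=C(\CBr)C(=O)OC | intermediate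
21 | methyl (2Z)-2-(bromomethyl)-4-oxobut-2-enoate | O=C/C=C(\CBr)C(=O)OC | intermediate
22 | methyl (2Z,4R,6E,10E)-2-(bromomethyl)-10-{[(tert-butyldimethylsilyl)oxy]methyl}-6-(1,3-dioxolan-2-yl)-4-[(4,4,5,5-tetramethyl-1,3,2-dioxaborolan-2-yl)oxy]-12-[(triethylsilyl)oxy]dodeca-2,6,10-trienoate | CC[Si](CC)(CC)OC/C=C(/CO[Si](C)(C)C(C)(C)C)CC/C=C(/C1OCCO1)C[C@@H](OB2OC(C)(C)C(C)(C)O2)/C=C(\CBr)C(=O)OC | intermediate
23 | methyl (2Z,4R,6E,10E)-2-(bromomethyl)-10-{[(tert-butyldimethylsilyl)oxy]methyl}-6-(1,3-dioxolan-2-yl)-4-hydroxy-12-[(triethylsilyl)oxy]dodeca-2,6,10-trienoate | CC[Si](CC)(CC)OC/C=C(/CO[Si](C)(C)C(C)(C)C)CC/C=C(/C1OCCO1)C[C@@H](O)/C=C(\CBr)C(=O)OC | intermediate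
24 | 3-methylbutanoyl chloride | CC(C)CC(Cl)=O | starting material
25 | methyl (2Z,4R,6E,10E)-2-(bromomethyl)-10-{[(tert-butyldimethylsilyl)oxy]methyl}-6-(1,3-dioxolan-2-yl)-4-[(3-methylbutanoyl)oxy]-12-[(triethylsilyl)oxy]dodeca-2,6,10-trienoate | CC[Si](CC)(CC)OC/C=C(/CO[Si](C)(C)C(C)(C)C)CC/C=C(/C1OCCO1)C[C@@H](OC(=O)CC(C)C)/C=C(\CBr)C(=O)OC | intermediate
26 | methyl (2Z,4R,6E,10E)-2-(bromomethyl)-10-{[(tert-butyldimethylsilyl)oxy]methyl}-6-(1,3-dioxolan-2-yl)-12-hydroxy-4-[(3-methylbutanoyl)oxy]dodeca-2,6,10-trienoate | OC/C=C(/CO[Si](C)(C)C(C)(C)C)CC/C=C(/C1OCCO1)C[C@@H](OC(=O)CC(C)C)/C=C(\CBr)C(=O)OC | intermediate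
27 | methyl (2Z,4R,6E,10E)-2-(bromomethyl)-10-{[(tert-butyldimethylsilyl)oxy]methyl}-6-(1,3-dioxolan-2-yl)-4-[(3-methylbutanoyl)oxy]-12-oxododeca-2,6,10-trienoate | O=C/C=C(/CO[Si](C)(C)C(C)(C)C)CC/C=C(/C1OCCO1)C[C@@H](OC(=O)CC(C)C)/C=C(\CBr)C(=O)OC | intermediate
28 | methyl 2-[(1S,2R,3E,7E,10R)-4-{[(tert-butyldimethylsilyl)oxy]methyl}-8-(1,3-dioxolan-2-yl)-10-[(3-methylbutanoyl)oxy]-2-[(trimethylsilyl)oxy]cyclodeca-3,7-dien-1-yl]prop-2-enoate | C=C(C(=O)OC)[C@@H]1[C@H](O[Si](C)(C)C)/C=C(/CO[Si](C)(C)C(C)(C)C)CC/C=C(/C2OCCO2)C[C@H]1OC(=O)CC(C)C | intermediate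
29 | methyl 2-[(1R,2R,3E,7E,10R)-4-{[(tert-butyldimethylsilyl)oxy]methyl}-8-(1,3-dioxolan-2-yl)-2-hydroxy-10-[(3-methylbutanoyl)oxy]cyclodeca-3,7-dien-1-yl]prop-2-enoate (same spatial arrangement as 28) | C=C(C(=O)OC)[C@@H]1[C@H](O)/C=C(/CO[Si](C)(C)C(C)(C)C)CC/C=C(/C2OCCO2)C[C@H]1OC(=O)CC(C)C | intermediate
30 | (3aS,4R,6E,10E,11aR)-10-{[(tert-butyldimethylsilyl)oxy]methyl}-6-(1,3-dioxolan-2-yl)-3-methylidene-2-oxo-2,3,3a,4,5,8,9,11a-octahydrocyclodeca[b]furan-4-yl 3-methylbutanoate | C=C1C(=O)O[C@@H]2/C=C(/CO[Si](C)(C)C(C)(C)C)CC/C=C(/C3OCCO3)C[C@@H](OC(=O)CC(C)C)[C@H]12 | intermediate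
31 | (3aS,4R,6E,10E,11aR)-6-formyl-10-(hydroxymethyl)-3-methylidene-2-oxo-2,3,3a,4,5,8,9,11a-octahydrocyclodeca[b]furan-4-yl 3-methylbutanoate | C=C1C(=O)O[C@@H]2/C=C(/CO)CC/C=C(/C=O)C[C@@H](OC(=O)CC(C)C)[C@H]12 | target

**Step count**

Total: 18 steps. Longest linear sequence: 11 steps (1, 2, 3, 5, 9, 13, 14, 15, 16, 17, 18).

**Steps most likely to fail**

Step 17 (the new ring closure). The allylchromium may lose the C8 isovalerate by 1,4-elimination, the enal may undergo chromium-mediated pinacol coupling, oligomers may form, or the ligand antipode may prove mismatched with the substrate bias. The fallback uses known chemistry and gives up catalysis and ligand control. It sets out from 27 and uses the classical stoichiometric Nozaki–Hiyama ring closure that has closed ten-membered germacranolide rings: 27 is added slowly to CrCl2 (6 equiv) in THF/DMF (final 1 mM) at 25 °C, without Mn, TMSCl or ligand. Diastereocontrol then rests on the substrate alone (A1,3 strain at C8 plus the tether). Aqueous work-up gives hydroxy ester 29, which lactonises and rejoins the route at 30. No compound outside the list is made (F0).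

Step 12 (release of the bromo-enal 21, on which step 13 depends). Aqueous acid may hydrolyse the allylic bromide or polymerise the doubly activated enal. The fallback avoids acid and makes the aldehyde by oxidative cleavage. It sets out from 18: a Morita–Baylis–Hillman reaction with (2E)-but-2-enal (1,4-diazabicyclo[2.2.2]octane) gives methyl (4E)-3-hydroxy-2-methylidenehex-4-enoate F1. N-Bromosuccinimide/Me2S converts it into methyl (2Z,4E)-2-(bromomethyl)hexa-2,4-dienoate F2. Ozonolysis (O3, CH2Cl2, −78 °C; then Me2S) cleaves only the electron-richer distal alkene, as in the classical preparation of 4-oxobut-2-enoates from sorbates, and the route is rejoined at 21.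

Step 18 (one-pot double unmasking). The conjugated dioxolane may hydrolyse slowly, and prolonged acid could harm the enal and allylic alcohol. The fallback separates the two events with orthogonal reagents. It sets out from 30: HF·pyridine/pyridine in THF at 0 °C removes only the silyl group and gives (3aS,4R,6E,10E,11aR)-6-(1,3-dioxolan-2-yl)-10-(hydroxymethyl)-3-methylidene-2-oxo-2,3,3a,4,5,8,9,11a-octahydrocyclodeca[b]furan-4-yl 3-methylbutanoate F3. The acetal is then cleaved under nearly neutral conditions (oxalic acid on wet silica gel, CH2Cl2, 25 °C), which rejoins the route at 31.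

**Further compounds**

F0 | step 17 | none | none
F1 | step 12 | methyl (4E)-3-hydroxy-2-methylidenehex-4-enoate (racemic) | C/C=C/C(O)C(=C)C(=O)OC
F2 | step 12 | methyl (2Z,4E)-2-(bromomethyl)hexa-2,4-dienoate | C/C=C/C=C(\CBr)C(=O)OC
F3 | step 18 | (3aS,4R,6E,10E,11aR)-6-(1,3-dioxolan-2-yl)-10-(hydroxymethyl)-3-methylidene-2-oxo-2,3,3a,4,5,8,9,11a-octahydrocyclodeca[b]furan-4-yl 3-methylbutanoate | C=C1C(=O)O[C@@H]2/C=C(/CO)CC/C=C(/C3OCCO3)C[C@@H](OC(=O)CC(C)C)[C@H]12
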